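## Retrosynthetic overview

1. The target comes from a penta-O-benzyl ether by global hydrogenolysis; both stereocentres are already in place.
2. Key disconnection, C3–C3a of the dihydrobenzofuran: the five-membered ring is made last, by PhI(OH)OTs ring contraction of a (2S)-2,4-diaryl-2H-chromene. Trivalent iodine makes C3 (the carbon alpha to the emerging ketone) an electrophile, the ring A carbon migrates from C4 to C3, C4 becomes the 3-aroyl carbonyl, and C3 is set trans to C2.
3. Both 2,4-dioxygenated aryl ketone units come from one aryllithium, added in one operation to the C4 carbonyl of a flavanone and to a side-chain nitrile, followed by dehydration to the 2H-chromene.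
4. The aryl–CH2 bond of the side chain comes from a Negishi coupling of a 6-bromoflavanone with (2-cyanoethyl)zinc bromide, a beta-metallated nitrile.
5. C2 is set by enantioselective palladium-catalysed conjugate addition of an arylboronic acid to 6-bromochromone. Ring order: pyranone ring (bought) → chromanone → 2H-chromene → dihydrofuran ring (by contraction).

Assumption: (R)-t-BuPyOX is taken, by analogy with additions to cyclic enones, as the ligand antipode that gives the (S)-flavanone; if the CD spectrum of 3 shows the opposite sense, the other antipode is used with no other change.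

## Route

Step 1
Reactants: 1 6-bromo-4H-chromen-4-one (6-bromochromone); 2 [4-(benzyloxy)phenyl]boronic acid
Product: 3 (2S)-2-[4-(benzyloxy)phenyl]-6-bromo-2,3-dihydro-4H-chromen-4-one
Conditions: Pd(OCOCF3)2 (5 mol%), (R)-t-BuPyOX (6 mol%), NH4PF6 (30 mol%), H2O (5 equiv), ClCH2CH2Cl, 60 °C
Reagents that add atoms: none
Why: Enantioselective conjugate addition of an arylboronic acid to a chromone with a cationic divalent palladium pyridine-oxazoline catalyst: the arylpalladium species adds to one face of C2=C3 and water protonates the palladium enolate, which sets C2 as S, while the aryl bromide survives because no zerovalent palladium is formed.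

Step 2
Reactants: 3 (2S)-2-[4-(benzyloxy)phenyl]-6-bromo-2,3-dihydro-4H-chromen-4-one; 4 (2-cyanoethyl)zinc bromide (0.5 M in THF)
Product: 5 3-{(2S)-2-[4-(benzyloxy)phenyl]-4-oxo-3,4-dihydro-2H-chromen-6-yl}propanenitrile
Conditions: Pd(OAc)2 (2 mol%), SPhos (4 mol%), THF, 25 to 40 °C
Reagents that add atoms: none
Why: Negishi cross-coupling (zerovalent palladium formed in situ) of the aryl bromide with a beta-zincated nitrile, a homoenolate-type donor, runs without base, so the flavanone, which ring-opens by retro-oxa-Michael reaction under base, keeps its C2 configuration.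

Step 3
Reactants: 6 4-bromobenzene-1,3-diol (4-bromoresorcinol)
Product: 7 2,4-bis(benzyloxy)-1-bromobenzene
Conditions: BnBr (2.3 equiv), K2CO3, DMF, 60 °C
Reagents that add atoms: benzyl bromide, BrCc1ccccc1
Why: Williamson ether synthesis on both phenols gives the benzyl-protected aryl bromide needed for the aryllithium.

Step 4
Reactants: 5 3-{(2S)-2-[4-(benzyloxy)phenyl]-4-oxo-3,4-dihydro-2H-chromen-6-yl}propanenitrile; 7 2,4-bis(benzyloxy)-1-bromobenzene
Product: 10 1-[2,4-bis(benzyloxy)phenyl]-3-{(2S)-2-[4-(benzyloxy)phenyl]-4-[2,4-bis(benzyloxy)phenyl]-2H-chromen-6-yl}propan-1-one, via aryllithium 8 (not isolated), via dilithiated bis-adduct 9 (not isolated)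
Conditions: 7 (2.6 equiv), n-BuLi (2.5 equiv), THF, −78 °C; add 5, −78 to −20 °C; then 1 M aq. HCl, THF, 0 °C to rt; product kept cold and dark
Reagents that add atoms: water, O
Why: Bromine–lithium exchange gives the aryllithium, which adds 1,2 to the flavanone carbonyl faster than it enolises it at −78 °C and adds once to the nitrile (the N-lithio ketimine cannot add again), and aqueous acid then hydrolyses the ketimine to the ketone and dehydrates the doubly benzylic tertiary alcohol (E1) to the only possible alkene C3=C4, leaving C2 untouched.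

Step 5
Reactants: 10 1-[2,4-bis(benzyloxy)phenyl]-3-{(2S)-2-[4-(benzyloxy)phenyl]-4-[2,4-bis(benzyloxy)phenyl]-2H-chromen-6-yl}propan-1-one
Product: 12 1-[2,4-bis(benzyloxy)phenyl]-3-{(2S,3S)-2-[4-(benzyloxy)phenyl]-3-[2,4-bis(benzyloxy)benzoyl]-2,3-dihydro-1-benzofuran-5-yl}propan-1-one, via phenyl(tosyloxy)iodanyl carbinol 11 (not isolated)
Conditions: PhI(OH)OTs (1.1 equiv), MeCN/CH2Cl2/H2O (8:1:1), −20 to 0 °C, dark; pH 7 buffer work-up
Reagents that add atoms: water, O (the C4 oxygen; interchangeable with the hydroxyl ligand of PhI(OH)OTs)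
Why: Proposed new method: electrophilic PhI(OH)OTs adds to C3 of the electron-rich C3=C4 bond anti to the C2 aryl group and water captures the doubly benzylic C4 cation; in adduct 11 the C2 aryl and C3 iodanyl groups are both pseudo-equatorial, so the ring bond C4–C4a is antiperiplanar to C3–I and the ring A ipso carbon (activated by the ortho ring oxygen) migrates from C4 to C3 with loss of PhI and inversion at C3 while the C4 hydroxyl collapses to the aryl ketone (semipinacol-type 1,2-aryl shift), so that the carbon alpha to the new ketone reacts as an electrophile (an enolonium equivalent) towards a nucleophilic arene carbon, C3 is set trans to C2 (3S) both by this stereospecific course and by acid-mediated equilibration, and C2 is not touched; the closest known reaction types are the PhI(OH)OTs oxidative 1,2-aryl rearrangement of 1,1-diarylalkenes to alpha-aryl ketones, the ring contraction of 1,2-dihydronaphthalenes to indanes with the same reagent, and the PhI(OAc)2 or Tl(NO3)3 ring contraction of flavanones to trans-2-aryl-2,3-dihydrobenzofuran-3-carboxylates.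

Step 6
Reactants: 12 1-[2,4-bis(benzyloxy)phenyl]-3-{(2S,3S)-2-[4-(benzyloxy)phenyl]-3-[2,4-bis(benzyloxy)benzoyl]-2,3-dihydro-1-benzofuran-5-yl}propan-1-one
Product: 13 1-(2,4-dihydroxyphenyl)-3-[(2S,3S)-3-(2,4-dihydroxybenzoyl)-2-(4-hydroxyphenyl)-2,3-dihydro-1-benzofuran-5-yl]propan-1-one (CNP0136359.1)
Conditions: H2 (1 atm), 10% Pd/C, EtOAc/THF, rt, stopped at uptake of 5 equiv H2; neutral work-up
Reagents that add atoms: none
Why: Catalytic hydrogenolysis cleaves the five primary benzyl aryl ethers much faster than the hindered cyclic C2–O bond or the electron-rich aryl ketones, and its neutral conditions avoid both the base-triggered E1cB ring-opening at C3 and acid ionisation at C2, so the trans (2S,3S) configuration is kept.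

## Compound list

1 | 6-bromo-4H-chromen-4-one | O=C1C=COc2ccc(Br)cc12 | starting material
2 | [4-(benzyloxy)phenyl]boronic acid | OB(O)c1ccc(OCc2ccccc2)cc1 | starting material
3 | (2S)-2-[4-(benzyloxy)phenyl]-6-bromo-2,3-dihydro-4H-chromen-4-one | O=C1C[C@@H](c2ccc(OCc3ccccc3)cc2)Oc2ccc(Br)cc12 | intermediate
4 | (2-cyanoethyl)zinc bromide | N#CCC[Zn]Br | starting material
5 | 3-{(2S)-2-[4-(benzyloxy)phenyl]-4-oxo-3,4-dihydro-2H-chromen-6-yl}propanenitrile | O=C1C[C@@H](c2ccc(OCc3ccccc3)cc2)Oc2ccc(CCC#N)cc12 | intermediate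
6 | 4-bromobenzene-1,3-diol | Oc1ccc(Br)c(O)c1 | starting material
7 | 2,4-bis(benzyloxy)-1-bromobenzene | Brc1ccc(OCc2ccccc2)cc1OCc1ccccc1 | intermediate
8 | [2,4-bis(benzyloxy)phenyl]lithium (not isolated) | [Li]c1ccc(OCc2ccccc2)cc1OCc1ccccc1 | intermediate
9 | dilithiated bis-adduct: lithium alkoxide of the (2S)-4-aryl-chroman-4-ol (C4 epimers) carrying the N-lithio ketimine of the side chain (not isolated) | [Li]OC1(c2ccc(OCc3ccccc3)cc2OCc2ccccc2)C[C@@H](c2ccc(OCc3ccccc3)cc2)Oc2ccc(CCC(=N[Li])c3ccc(OCc4ccccc4)cc3OCc3ccccc3)cc12 | intermediate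
10 | 1-[2,4-bis(benzyloxy)phenyl]-3-{(2S)-2-[4-(benzyloxy)phenyl]-4-[2,4-bis(benzyloxy)phenyl]-2H-chromen-6-yl}propan-1-one | O=C(CCc1ccc2c(c1)C(c1ccc(OCc3ccccc3)cc1OCc1ccccc1)=C[C@@H](c1ccc(OCc3ccccc3)cc1)O2)c1ccc(OCc2ccccc2)cc1OCc1ccccc1 | intermediate
11 | phenyl(tosyloxy)iodanyl carbinol: 4-hydroxy-3-[phenyl(tosyloxy)iodanyl]chroman formed from 10; C2 spatially as in 10 (formally 2R because C3 now outranks the aryl group), iodanyl group trans to the C2 aryl group (3R), C4 epimers (not isolated) | O=C(CCc1ccc2c(c1)C(O)(c1ccc(OCc3ccccc3)cc1OCc1ccccc1)[C@H](I(OS(=O)(=O)c1ccc(C)cc1)c1ccccc1)[C@@H](c1ccc(OCc3ccccc3)cc1)O2)c1ccc(OCc2ccccc2)cc1OCc1ccccc1 | intermediate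
12 | 1-[2,4-bis(benzyloxy)phenyl]-3-{(2S,3S)-2-[4-(benzyloxy)phenyl]-3-[2,4-bis(benzyloxy)benzoyl]-2,3-dihydro-1-benzofuran-5-yl}propan-1-one | O=C(CCc1ccc2c(c1)[C@H](C(=O)c1ccc(OCc3ccccc3)cc1OCc1ccccc1)[C@@H](c1ccc(OCc3ccccc3)cc1)O2)c1ccc(OCc2ccccc2)cc1OCc1ccccc1 | intermediate
13 | 1-(2,4-dihydroxyphenyl)-3-[(2S,3S)-3-(2,4-dihydroxybenzoyl)-2-(4-hydroxyphenyl)-2,3-dihydro-1-benzofuran-5-yl]propan-1-one | O=C(CCc1ccc2c(c1)[C@H](C(=O)c1ccc(O)cc1O)[C@@H](c1ccc(O)cc1)O2)c1ccc(O)cc1O | target

## Step count and risks

Total steps: 6. Longest linear sequence: 5 steps (1 → 3 → 5 → 10 → 12 → 13); step 3 is a one-step side branch.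

The three steps most likely to fail are steps 4, 5 and 6.

The double aryllithium addition (step 4) can fail through enolisation and ring-opening of the flavanone (loss of ee), alpha-deprotonation of the nitrile, or rearrangement of the ortho-benzyloxy aryllithium on warming. The fallback sets out from 3 and comes back at 10, and makes the side-chain ketone by a cyclopropanol ring-opening coupling instead of a nitrile addition. Compound 3 is treated with 8 (1.2 equiv, THF, −78 °C) and then aqueous HCl to give (2S)-2-[4-(benzyloxy)phenyl]-4-[2,4-bis(benzyloxy)phenyl]-6-bromo-2H-chromene F1. Separately, 8 is added to excess methyl chloroformate at −78 °C to give methyl 2,4-bis(benzyloxy)benzoate F2, which a Kulinkovich reaction (EtMgBr, Ti(OiPr)4, THF) converts into 1-[2,4-bis(benzyloxy)phenyl]cyclopropan-1-ol F3. Coupling of F1 with F3 (Pd(OAc)2, XPhos, Cs2CO3, toluene, 80 °C) opens the cyclopropanol to a palladium homoenolate and gives the beta-aryl ketone 10 directly; compound 4 is not needed.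

The ring contraction (step 5) is the riskiest step. It can fail by migration of the exocyclic aryl group (giving a 2,3-diarylchroman-4-one), by oxidation of the chromene to the 2,4-diarylchromenylium salt, or by attack of the iodane on the electron-rich rings. The fallback sets out from 5 and comes back at 12, and moves the contraction to the ketone oxidation level, where it is a known reaction of flavanones. Compound 5 with PhI(OAc)2, catalytic H2SO4 and HC(OMe)3 at rt gives methyl (2S,3S)-2-[4-(benzyloxy)phenyl]-5-(2-cyanoethyl)-2,3-dihydro-1-benzofuran-3-carboxylate F4 (ring A shifts from C4 to C3 of the enol ether, C4 ends as the ester, C2 untouched, trans). MeNHOMe·HCl and i-PrMgCl (THF, −20 °C) convert F4 into (2S,3S)-2-[4-(benzyloxy)phenyl]-5-(2-cyanoethyl)-N-methoxy-N-methyl-2,3-dihydro-1-benzofuran-3-carboxamide F5. Aryllithium 8 (2.5 equiv, −78 °C, then aqueous HCl) adds to the amide and to the nitrile to give 12. This is one step longer, and the acidity of C3–H towards the aryllithium is its weak point.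

The hydrogenolysis (step 6) can over-reduce, cleaving the benzylic C2–O bond or reducing an aryl ketone. The fallback sets out from 12 and comes back at 13 without a new compound: BCl3 with pentamethylbenzene as cation scavenger in CH2Cl2 at −78 °C removes the five benzyl groups by Lewis-acid dealkylation, with no hydrogen or palladium present, followed by a cold methanol quench and neutral work-up.

## Further compounds

F1 | step 4 | (2S)-2-[4-(benzyloxy)phenyl]-4-[2,4-bis(benzyloxy)phenyl]-6-bromo-2H-chromene | Brc1ccc2c(c1)C(c1ccc(OCc3ccccc3)cc1OCc1ccccc1)=C[C@@H](c1ccc(OCc3ccccc3)cc1)O2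
F2 | step 4 | methyl 2,4-bis(benzyloxy)benzoate | COC(=O)c1ccc(OCc2ccccc2)cc1OCc1ccccc1
F3 | step 4 | 1-[2,4-bis(benzyloxy)phenyl]cyclopropan-1-ol | OC1(CC1)c1ccc(OCc2ccccc2)cc1OCc1ccccc1
F4 | step 5 | methyl (2S,3S)-2-[4-(benzyloxy)phenyl]-5-(2-cyanoethyl)-2,3-dihydro-1-benzofuran-3-carboxylate | N#CCCc1ccc2c(c1)[C@H](C(=O)OC)[C@@H](c1ccc(OCc3ccccc3)cc1)O2
F5 | step 5 | (2S,3S)-2-[4-(benzyloxy)phenyl]-5-(2-cyanoethyl)-N-methoxy-N-methyl-2,3-dihydro-1-benzofuran-3-carboxamide | N#CCCc1ccc2c(c1)[C@H](C(=O)N(C)OC)[C@@H](c1ccc(OCc3ccccc3)cc1)O2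
F0 | step 6 | none | none
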